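**Remark on the chemistry:** the target has no stereogenic element. The only configurational features on the route are the E double bond of 7 and the two transient bridgehead centres of 12, which form as a racemate and are lost again in the same flask.

## The problem

The target is a biflavone in which a diaryl ether joins C8 of unit 1, a 5-hydroxy-7-methoxy-2-(4-methoxyphenyl)chromen-4-one (rings A, B, C), to C4' of unit 2, a 5,7-dihydroxyflavone (rings D, E, F) whose 2-aryl ring E carries the ether oxygen para to C2. No stereocentre or axis needs control, so the task is one of connectivity and of telling seven oxygen atoms apart. The ether oxygen on C8 lies between C7–OMe and C8a–O1 on a fully substituted edge of ring A, which makes a late copper-mediated or SNAr arylation of an 8-hydroxyflavone the least attractive bond to form. Unit 1 must finish with a free 5-OH beside 7-OMe and 4'-OMe, and unit 2 with free 5-OH and 7-OH, so the protecting groups must allow exactly three phenols to be unmasked. The pyranone rings do not tolerate hot concentrated alkali, which opens them, and once the 5-OH of unit 1 is free, hot strong protic acid can move the C8 substituent to C6 by Wessely–Moser isomerisation. The enabling feature is that ring E is a 1,4-disubstituted benzene with the ether oxygen on C4' and the carbon that becomes C2 of unit 2 on C1'. An oxygen-substituted alkyne and a 2-pyranone-5-carboxylate give exactly this pattern after loss of CO2, so ring E can be assembled on the C8 oxygen instead of being coupled to it.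

## Retrosynthesis

**27 to 26.** Three O–C(alkyl) bonds are cut: the two benzylic O–CH2 bonds on ring D and the O–CH3 bond at C5 of unit 1. Benzyl is chosen for unit 2 because methyl ethers there could not be told apart from 7-OMe and 4'-OMe. The 5-OMe of unit 1 is the one methyl ether that a chelating Lewis acid removes, because it is peri to the C4 carbonyl. Keeping it methylated to the end also means ring C is closed on a ring A with a single free phenol, so no 6- versus 8-aryloxy ambiguity can arise. The forward reaction must cleave two benzyl ethers and one methyl ether and leave two methyl ethers and the diaryl ether alone.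

**26 to 25 to 21 + 23 (and 23 to 22).** O1–C2 of unit 2 is cut first (cyclodehydration of diketone 25), then C2–C3 of unit 2 (acylation of the enolate of acetophenone 23 by the ring E carboxyl of acid 21). A chalcone route would need ring E at the aldehyde level and an oxidative closure. The carboxyl level is what the key step delivers, so the diketone route costs no redox adjustment. The cut removes rings F and D and leaves acid 21 and acetophenone 23, which is one benzylation away from 2,4,6-trihydroxyacetophenone 22. The forward acylation must occur at the acid chloride and not at the pyranone of unit 1.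

**21 to 20 to 19 to 17 + 18.** After ester hydrolysis (21 to 20), O1–C2 and then C2–C3 of unit 1 are cut in the same way, giving ortho-hydroxyacetophenone 17 and 4-methoxybenzoyl chloride 18. Unit 1 is built before unit 2 because the ring A chemistry of the next paragraph uses hydrogenolysis and a hot Lewis acid, which the benzyl ethers of unit 2 would not survive. The methyl ester rides through as a latent acyl donor. The precursor 17 is a diaryl ether with one acetyl group.

**17 to 14 to 13.** The bond from ring A to the acetyl carbon (future C4a–C4) and the benzyl O–C bond are cut. The acetyl group is placed after the key step because a ketone would not survive the n-BuLi of step 4. The forward acylation must go to the single position ortho to the freed phenol (future C4a) and not to the position between the two methoxy groups (future C6).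

**13 to 10 + 11.** The C4'–C3' and C5'–C6' bonds of ring E are cut. The alkyne carbons of ynol ether 10 become C4' and C5', and C3, C4, C5 and C6 of methyl coumalate 11 become C3', C2', C1' and C6'. Against the neighbouring cut of the C8–O–C4' bond itself, this avoids any arylation of the hindered oxygen and brings in the carboxyl carbon for unit 2 at the same time. The forward reaction needs one regiochemical outcome, oxygen para to the ester.

**10 to 7 to 4 + 5, and 4 to 2 to 1.** The ynol ether comes from the (E)-1,2-dichlorovinyl ether 7, made from phenol 4 and trichloroethylene 5. The O–C bond that ends as the diaryl ether bond is therefore made with a small linear electrophile. Phenol 4 comes from commercial aldehyde 1 by benzylation and Dakin-type oxidation, which converts the formyl carbon into the future C8 oxygen with the right neighbours (OMe on one side, OBn on the other).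

## Roads not taken

Alternative 1: ring A is made by thermal ring expansion of a 4-hydroxycyclobutenone. The cut is C4a–C5 of unit 1, with C8–C8a set earlier by 1,2-addition of a metalated pyranone to a squarate-type carbonyl group. The precursor would be the cyclobutenone 4-hydroxy-3-methoxy-4-[6-(4-methoxyphenyl)-4-oxo-4H-pyran-2-yl]cyclobut-2-en-1-one A2. On heating in xylene, A2 should open to a dienylketene and close onto the pyranone to give 5,8-dihydroxy-7-methoxy-2-(4-methoxyphenyl)-4H-chromen-4-one A1.
- Merits: A1 has 5-OH free, 7-OMe in place and the C8 hydroxyl uniquely marked. It needs neither a late selective demethylation nor a regioselective acylation of ring A, and in both respects it is better than the chosen plan.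
- Weak points: the synthesis of A2 needs a 4-pyranone metalated next to its ring oxygen, which is not a routine nucleophile. More seriously, A1 still has to be arylated at the C8 hydroxyl between C7–OMe and O1, which is the bond identified above as the hardest. Unit 2 would then still have to be built linearly from the new aryl ring.
- Comparison: the chosen plan sets against this that its ether bond is made on a small phenol with a two-carbon electrophile, and that ring E arrives with the carboxyl carbon for unit 2 attached.

Alternative 2: a two-directional bichalcone with double oxidative closure. The cuts are O1–C2 of both units. The bichalcone (2E)-1-[3-(4-{(1E)-3-[2,4-bis(benzyloxy)-6-hydroxyphenyl]-3-oxoprop-1-en-1-yl}phenoxy)-2-hydroxy-4,6-dimethoxyphenyl]-3-(4-methoxyphenyl)prop-2-en-1-one A4 carries one free ortho-hydroxyl on each ketone ring. Heating A4 with catalytic I2 in DMSO would close rings C and F at once. The product would be A3, which is the same protected biflavone as 26.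
- Merits: one operation closes both pyranones, and after the diaryl ether the endgame is shorter than the chosen one (two aldol condensations and one double cyclisation against five steps).
- Weak points: the two chalcone halves of A4 differ, so the linchpin 4-(3-acetyl-2-hydroxy-4,6-dimethoxyphenoxy)benzaldehyde A5 carries both a methyl ketone and an aldehyde and can condense with itself. The condensations would have to be staged or one carbonyl masked, which uses up part of the step advantage. Hot I2/DMSO generates HI in the presence of two benzyl ethers and two electron-rich rings, so debenzylation and ring iodination are possible on the way from A4 to A3. The diaryl ether of A5 must still come from arylation of a hindered phenol.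
- Comparison: the chosen plan differentiates its two acyl components by oxidation level (ester and acetyl), so no cross-condensation can occur, and it avoids the O-arylation.

Alternative 3: aryne insertion. The cuts are C8a–O1 and C4a–C4 of unit 2. CsF would release the corresponding aryne from 3,5-bis(benzyloxy)-2-(trimethylsilyl)phenyl trifluoromethanesulfonate A7. The aryne would insert into the carboxyl C–O bond of 3-(4-{[5,7-dimethoxy-2-(4-methoxyphenyl)-4-oxo-4H-chromen-8-yl]oxy}phenyl)prop-2-ynoic acid A8. The product would be the ortho-hydroxyaryl ynone 1-[2,4-bis(benzyloxy)-6-hydroxyphenyl]-3-(4-{[5,7-dimethoxy-2-(4-methoxyphenyl)-4-oxo-4H-chromen-8-yl]oxy}phenyl)prop-2-yn-1-one A6.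
- Merits: the regiochemistry is favourable, since a 3-alkoxyaryne takes the oxygen nucleophile at the distal carbon and the acyl group next to the alkoxy group, which gives exactly the 2-hydroxy-4,6-dialkoxyaryl ketone of A6. The conditions are mild and the fragment coupling is late and convergent, more convergent than the linear endgame chosen here.
- Weak points: A7 needs several steps. A8 needs complete unit 1, the diaryl ether made by some other means, and an alkynoic acid that can decarboxylate. Simple O-arylation of the carboxylate competes with acyl migration. The step closes no ring, so A6 must still be cyclised 6-endo in competition with 5-exo closure to an aurone.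
- Comparison: the chosen plan uses the ester carbon of 13 for the same purpose with shelf reagents and does not leave the ether bond to be solved elsewhere.

Key step: step 5

## Route

Step 1
Reactants: 1 2-hydroxy-4,6-dimethoxybenzaldehyde
Product: 2 2-(benzyloxy)-4,6-dimethoxybenzaldehyde
Conditions: BnBr, K2CO3, DMF, 60 °C
Reagents that add atoms: benzyl bromide, BrCc1ccccc1
Why: Williamson etherification; the phenol is acidified by the ortho-formyl group, so K2CO3 is sufficient.

Step 2
Reactants: 2 2-(benzyloxy)-4,6-dimethoxybenzaldehyde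
Product: 4 2-(benzyloxy)-4,6-dimethoxyphenol, via aryl formate 3 (not isolated)
Conditions: mCPBA, CH2Cl2, 0 °C → rt; then cat. K2CO3, MeOH, rt
Reagents that add atoms: mCPBA, OOC(=O)c1cccc(Cl)c1
Why: Dakin-type Baeyer–Villiger oxidation; the electron-rich aryl group migrates to give formate 3, and methanolysis frees the phenol, which places the future C8 oxygen between OMe and OBn.

Step 3
Reactants: 4 2-(benzyloxy)-4,6-dimethoxyphenol; 5 trichloroethylene
Product: 7 1-(benzyloxy)-2-{[(E)-1,2-dichloroethenyl]oxy}-3,5-dimethoxybenzene, via dichloroacetylene 6 (not isolated)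
Conditions: K2CO3, DMF, 70 °C
Reagents that add atoms: none
Why: Known O-dichlorovinylation of phenols: base dehydrochlorinates 5 to dichloroacetylene, and anti addition of the phenoxide gives the E ether. The slim electrophile is not hindered by the two ortho substituents.

Step 4
Reactants: 7 1-(benzyloxy)-2-{[(E)-1,2-dichloroethenyl]oxy}-3,5-dimethoxybenzene
Product: 10 1-(benzyloxy)-2-(ethynyloxy)-3,5-dimethoxybenzene, via chloroethynyl ether 8 (not isolated), via lithium acetylide 9 (not isolated)
Conditions: n-BuLi (2.2 equiv), THF, −78 → −40 °C; then sat. aq NH4Cl, −78 °C; solvent exchange to toluene, used at once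
Reagents that add atoms: none
Why: Known ynol ether synthesis from 1,2-dichlorovinyl ethers: deprotonation and loss of LiCl give 8, Li–Cl exchange gives 9, and protonation gives 10. An aryl ethynyl ether has no beta-hydrogen for retro-ene loss of ketene, but it can oligomerise, so it is kept in solution.

Step 5
Reactants: 10 1-(benzyloxy)-2-(ethynyloxy)-3,5-dimethoxybenzene; 11 methyl coumalate (methyl 2-oxo-2H-pyran-5-carboxylate)
Product: 13 methyl 4-[2-(benzyloxy)-4,6-dimethoxyphenoxy]benzoate, via bicyclic lactone 12 (not isolated)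
Conditions: 11 (2 equiv), toluene, 100 °C, sealed tube
Reagents that add atoms: none
Why: Proposed new method: the ether oxygen raises the HOMO of 10 and puts its largest coefficient on the terminal carbon, while the LUMO of 11 is largest at C6 (beta to the ester and bound to the ring oxygen), so an asynchronous inverse-electron-demand [4+2] addition should join the terminal carbon to C6 and the oxygen-bearing carbon to C3. The closest known reaction type is the Diels–Alder/retro-Diels–Alder benzannulation of methyl coumalate with ynamines, enol ethers and ketene acetals, in which the donor-bearing carbon ends para to the ester; a terminal aryloxyalkyne has not been used in it. Ring E closes by an intermolecular two-bond [4+2] annulation (four carbons of 11, two of 10) to the bridged lactone 12, and the irreversible retro-[4+2] loss of CO2 gives the benzene directly, with no oxidation or elimination step. The two bridgehead centres of 12 are fixed relative to each other by the bicycle, form as a racemate and disappear on aromatisation, so no stereocontrol is required. The one selectivity needed is regiochemical (para against meta aryloxybenzoate), and it rests on the matched polarisation described; the crowded ring A is three atoms from the reacting terminus and should not override it. An excess of 11 and moderate dilution are meant to let the cycloaddition outrun self-addition of the ynol ether.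

Step 6
Reactants: 13 methyl 4-[2-(benzyloxy)-4,6-dimethoxyphenoxy]benzoate
Product: 14 methyl 4-(2-hydroxy-4,6-dimethoxyphenoxy)benzoate
Conditions: H2 (1 atm), Pd/C, EtOAc/MeOH, rt
Reagents that add atoms: none
Why: Hydrogenolysis of an aryl benzyl ether; the diaryl ether, ester and methyl ethers are inert under these conditions.

Step 7
Reactants: 14 methyl 4-(2-hydroxy-4,6-dimethoxyphenoxy)benzoate
Product: 17 methyl 4-(3-acetyl-2-hydroxy-4,6-dimethoxyphenoxy)benzoate, via aryl acetate 15 (not isolated), via difluoroboron chelate 16 (not isolated)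
Conditions: Ac2O, BF3·OEt2, AcOH, 80 °C; then H2O/MeOH, 60 °C
Reagents that add atoms: acetic anhydride, CC(=O)OC(C)=O
Why: O-acetylation followed by BF3-promoted Fries migration (Friedel–Crafts acylation) to the only free ortho position gives chelate 16 as the thermodynamic sink, which is hydrolysed on work-up. The other free position lies between two methoxy groups, one of them pushed over it by the neighbouring aryloxy group, and has no chelating neighbour.

Step 8
Reactants: 17 methyl 4-(3-acetyl-2-hydroxy-4,6-dimethoxyphenoxy)benzoate; 18 4-methoxybenzoyl chloride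
Product: 19 methyl 4-{2-hydroxy-4,6-dimethoxy-3-[3-(4-methoxyphenyl)-3-oxopropanoyl]phenoxy}benzoate
Conditions: LiN(SiMe3)2 (3.2 equiv), THF, −78 → −20 °C; then 18, −78 °C → rt; aq HCl
Reagents that add atoms: none
Why: C-aroylation of the phenoxide–enolate dianion of an ortho-hydroxyacetophenone (a one-flask equivalent of the Baker–Venkataraman sequence); any O-aroylated material rearranges to the same diketone under the excess base. The deactivated methyl benzoate is not attacked at low temperature.

Step 9
Reactants: 19 methyl 4-{2-hydroxy-4,6-dimethoxy-3-[3-(4-methoxyphenyl)-3-oxopropanoyl]phenoxy}benzoate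
Product: 20 methyl 4-{[5,7-dimethoxy-2-(4-methoxyphenyl)-4-oxo-4H-chromen-8-yl]oxy}benzoate
Conditions: AcOH, cat. H2SO4, 90 °C
Reagents that add atoms: none
Why: Acid-catalysed cyclodehydration of a 1-(2-hydroxyaryl)-1,3-diketone closes pyranone ring C; only one phenol is present, so only the 8-aryloxy isomer can form.

Step 10
Reactants: 20 methyl 4-{[5,7-dimethoxy-2-(4-methoxyphenyl)-4-oxo-4H-chromen-8-yl]oxy}benzoate
Product: 21 4-{[5,7-dimethoxy-2-(4-methoxyphenyl)-4-oxo-4H-chromen-8-yl]oxy}benzoic acid
Conditions: LiOH·H2O, THF/MeOH/H2O, rt; then 1 M HCl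
Reagents that add atoms: lithium hydroxide, [Li+].[OH-]
Why: Saponification of a methyl benzoate under conditions far milder than the hot concentrated alkali needed to open a flavone pyranone ring.

Step 11
Reactants: 22 2,4,6-trihydroxyacetophenone
Product: 23 1-[2,4-bis(benzyloxy)-6-hydroxyphenyl]ethan-1-one
Conditions: BnBr (2.1 equiv), K2CO3, DMF, rt
Reagents that add atoms: benzyl bromide, BrCc1ccccc1
Why: Williamson benzylation; the hydroxyl chelated to the acetyl group is the least nucleophilic, so two equivalents give the known 4,6-dibenzyl ether.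

Step 12
Reactants: 21 4-{[5,7-dimethoxy-2-(4-methoxyphenyl)-4-oxo-4H-chromen-8-yl]oxy}benzoic acid; 23 1-[2,4-bis(benzyloxy)-6-hydroxyphenyl]ethan-1-one
Product: 25 1-[2,4-bis(benzyloxy)-6-hydroxyphenyl]-3-(4-{[5,7-dimethoxy-2-(4-methoxyphenyl)-4-oxo-4H-chromen-8-yl]oxy}phenyl)propane-1,3-dione, via acid chloride 24 (not isolated)
Conditions: 21, (COCl)2 (1.2 equiv), cat. DMF, CH2Cl2, 0 °C → rt, evaporate; 23, LiN(SiMe3)2 (3.1 equiv), THF, −78 °C; then 24, −78 °C → rt; aq HCl
Reagents that add atoms: none
Why: Acid chloride formation, then C-acylation of the dianion of 23 as in step 8; the acid chloride is much more electrophilic than the pyranone carbonyl or C2 of unit 1, and no hydroxide is present to open ring C.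

Step 13
Reactants: 25 1-[2,4-bis(benzyloxy)-6-hydroxyphenyl]-3-(4-{[5,7-dimethoxy-2-(4-methoxyphenyl)-4-oxo-4H-chromen-8-yl]oxy}phenyl)propane-1,3-dione
Product: 26 5,7-bis(benzyloxy)-2-(4-{[5,7-dimethoxy-2-(4-methoxyphenyl)-4-oxo-4H-chromen-8-yl]oxy}phenyl)-4H-chromen-4-one
Conditions: cat. p-TsOH·H2O, toluene, 90 °C
Reagents that add atoms: none
Why: Acid-catalysed cyclodehydration closes pyranone ring F; a sulfonic acid in toluene is chosen over H2SO4/AcOH to spare the benzyl ethers.

Step 14
Reactants: 26 5,7-bis(benzyloxy)-2-(4-{[5,7-dimethoxy-2-(4-methoxyphenyl)-4-oxo-4H-chromen-8-yl]oxy}phenyl)-4H-chromen-4-one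
Product: 27 5,7-dihydroxy-2-(4-{[5-hydroxy-7-methoxy-2-(4-methoxyphenyl)-4-oxo-4H-chromen-8-yl]oxy}phenyl)-4H-chromen-4-one
Conditions: BCl3, pentamethylbenzene, CH2Cl2, −78 → 0 °C; then H2O
Reagents that add atoms: none
Why: BCl3 cleaves aryl benzyl ethers at low temperature, with pentamethylbenzene trapping the benzyl cation, and through chelation to the C4 carbonyl it also removes the peri 5-O-methyl group of unit 1. The 7- and 4'-methyl ethers and the diaryl ether have no such assistance, and the cold aprotic medium gives no opening for Wessely–Moser isomerisation.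

## Compound list

1 | 2-hydroxy-4,6-dimethoxybenzaldehyde | COc1cc(O)c(C=O)c(OC)c1 | starting material
2 | 2-(benzyloxy)-4,6-dimethoxybenzaldehyde | COc1cc(OCc2ccccc2)c(C=O)c(OC)c1 | intermediate
3 | 2-(benzyloxy)-4,6-dimethoxyphenyl formate | O=COc1c(OC)cc(OC)cc1OCc1ccccc1 | intermediate
4 | 2-(benzyloxy)-4,6-dimethoxyphenol | Oc1c(OC)cc(OC)cc1OCc1ccccc1 | intermediate
5 | trichloroethylene | ClC=C(Cl)Cl | starting material
6 | dichloroacetylene | ClC#CCl | intermediate
7 | 1-(benzyloxy)-2-{[(E)-1,2-dichloroethenyl]oxy}-3,5-dimethoxybenzene | Cl/C=C(/Cl)Oc1c(OC)cc(OC)cc1OCc1ccccc1 | intermediate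
8 | 1-(benzyloxy)-2-[(chloroethynyl)oxy]-3,5-dimethoxybenzene | ClC#COc1c(OC)cc(OC)cc1OCc1ccccc1 | intermediate
9 | lithium [2-(benzyloxy)-4,6-dimethoxyphenoxy]acetylide | [Li+].[C-]#COc1c(OC)cc(OC)cc1OCc1ccccc1 | intermediate
10 | 1-(benzyloxy)-2-(ethynyloxy)-3,5-dimethoxybenzene | C#COc1c(OC)cc(OC)cc1OCc1ccccc1 | intermediate
11 | methyl coumalate (methyl 2-oxo-2H-pyran-5-carboxylate) | COC(=O)c1ccc(=O)oc1 | starting material
12 | methyl 5-[2-(benzyloxy)-4,6-dimethoxyphenoxy]-3-oxo-2-oxabicyclo[2.2.2]octa-5,7-diene-7-carboxylate (racemic; one enantiomer drawn) | O=C1O[C@H]2C=C(Oc3c(OC)cc(OC)cc3OCc3ccccc3)[C@@H]1C=C2C(=O)OC | intermediate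
13 | methyl 4-[2-(benzyloxy)-4,6-dimethoxyphenoxy]benzoate | COC(=O)c1ccc(Oc2c(OC)cc(OC)cc2OCc2ccccc2)cc1 | intermediate
14 | methyl 4-(2-hydroxy-4,6-dimethoxyphenoxy)benzoate | COC(=O)c1ccc(Oc2c(OC)cc(OC)cc2O)cc1 | intermediate
15 | methyl 4-[2-(acetyloxy)-4,6-dimethoxyphenoxy]benzoate | COC(=O)c1ccc(Oc2c(OC)cc(OC)cc2OC(C)=O)cc1 | intermediate
16 | O,O-difluoroboron chelate of methyl 4-(3-acetyl-2-hydroxy-4,6-dimethoxyphenoxy)benzoate | COC(=O)c1ccc(Oc2c(OC)cc(OC)c3c2O[B-](F)(F)[O+]=C3C)cc1 | intermediate
17 | methyl 4-(3-acetyl-2-hydroxy-4,6-dimethoxyphenoxy)benzoate | COC(=O)c1ccc(Oc2c(OC)cc(OC)c(C(C)=O)c2O)cc1 | intermediate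
18 | 4-methoxybenzoyl chloride | COc1ccc(C(=O)Cl)cc1 | starting material
19 | methyl 4-{2-hydroxy-4,6-dimethoxy-3-[3-(4-methoxyphenyl)-3-oxopropanoyl]phenoxy}benzoate | COC(=O)c1ccc(Oc2c(OC)cc(OC)c(C(=O)CC(=O)c3ccc(OC)cc3)c2O)cc1 | intermediate
20 | methyl 4-{[5,7-dimethoxy-2-(4-methoxyphenyl)-4-oxo-4H-chromen-8-yl]oxy}benzoate | COC(=O)c1ccc(Oc2c(OC)cc(OC)c3c(=O)cc(-c4ccc(OC)cc4)oc23)cc1 | intermediate
21 | 4-{[5,7-dimethoxy-2-(4-methoxyphenyl)-4-oxo-4H-chromen-8-yl]oxy}benzoic acid | OC(=O)c1ccc(Oc2c(OC)cc(OC)c3c(=O)cc(-c4ccc(OC)cc4)oc23)cc1 | intermediate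
22 | 2,4,6-trihydroxyacetophenone | CC(=O)c1c(O)cc(O)cc1O | starting material
23 | 1-[2,4-bis(benzyloxy)-6-hydroxyphenyl]ethan-1-one | CC(=O)c1c(O)cc(OCc2ccccc2)cc1OCc1ccccc1 | intermediate
24 | 4-{[5,7-dimethoxy-2-(4-methoxyphenyl)-4-oxo-4H-chromen-8-yl]oxy}benzoyl chloride | ClC(=O)c1ccc(Oc2c(OC)cc(OC)c3c(=O)cc(-c4ccc(OC)cc4)oc23)cc1 | intermediate
25 | 1-[2,4-bis(benzyloxy)-6-hydroxyphenyl]-3-(4-{[5,7-dimethoxy-2-(4-methoxyphenyl)-4-oxo-4H-chromen-8-yl]oxy}phenyl)propane-1,3-dione | COc1ccc(-c2cc(=O)c3c(OC)cc(OC)c(Oc4ccc(C(=O)CC(=O)c5c(O)cc(OCc6ccccc6)cc5OCc5ccccc5)cc4)c3o2)cc1 | intermediate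
26 | 5,7-bis(benzyloxy)-2-(4-{[5,7-dimethoxy-2-(4-methoxyphenyl)-4-oxo-4H-chromen-8-yl]oxy}phenyl)-4H-chromen-4-one | COc1ccc(-c2cc(=O)c3c(OC)cc(OC)c(Oc4ccc(-c5cc(=O)c6c(OCc7ccccc7)cc(OCc7ccccc7)cc6o5)cc4)c3o2)cc1 | intermediate
27 | 5,7-dihydroxy-2-(4-{[5-hydroxy-7-methoxy-2-(4-methoxyphenyl)-4-oxo-4H-chromen-8-yl]oxy}phenyl)-4H-chromen-4-one | COc1ccc(-c2cc(=O)c3c(O)cc(OC)c(Oc4ccc(-c5cc(=O)c6c(O)cc(O)cc6o5)cc4)c3o2)cc1 | target

## Step count and least certain steps

Total step count: 14. Longest linear sequence: 13 steps (steps 1 to 10 and 12 to 14); step 11 is a one-step side branch.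

**Step 5 (key step, proposed new method).** The most likely failure is self-addition or oligomerisation of the terminal ynol ether outrunning a slow cycloaddition. The second is erosion of regiocontrol towards the meta aryloxybenzoate if the aryloxy oxygen, whose lone pair is shared with ring A, polarises the alkyne less than an alkoxy or amino group does. The fallback uses known chemistry and gives up the cycloaddition. It sets out from phenol 4, which is heated with 4-fluorobenzaldehyde and K2CO3 in DMF (SNAr, precedented for ortho,ortho-disubstituted phenoxides with this activated fluoroarene) to give 4-[2-(benzyloxy)-4,6-dimethoxyphenoxy]benzaldehyde F1. Pinnick oxidation (NaClO2, NaH2PO4, 2-methyl-2-butene) gives 4-[2-(benzyloxy)-4,6-dimethoxyphenoxy]benzoic acid F2, and MeI/K2CO3 returns the route to 13.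

**Step 4.** The terminal aryl ethynyl ether may hydrate or oligomerise during work-up and solvent exchange, and n-BuLi may begin to lithiate the ring positions between two alkoxy groups if the temperature rises. The fallback sets out from 7 and traps acetylide 9 with Me3SiCl instead of a proton, giving the storable {[2-(benzyloxy)-4,6-dimethoxyphenoxy]ethynyl}trimethylsilane F3. Heating F3 with 11 should give, through the silylated adduct methyl 5-[2-(benzyloxy)-4,6-dimethoxyphenoxy]-3-oxo-6-(trimethylsilyl)-2-oxabicyclo[2.2.2]octa-5,7-diene-7-carboxylate F4, the aryl silane methyl 4-[2-(benzyloxy)-4,6-dimethoxyphenoxy]-3-(trimethylsilyl)benzoate F5. Protodesilylation with CF3CO2H in CH2Cl2 then comes back to 13. This fallback still depends on the cycloaddition, now with a bulkier dienophile; if that also fails, the SNAr fallback of step 5 applies.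

**Step 7.** Acylation may go to the ring position between the two methoxy groups, or the reaction may stall at the O-acetate. The fallback sets out from 14 and uses a strictly ortho-directed formylation (MgCl2, Et3N, paraformaldehyde, MeCN, reflux) to give methyl 4-(3-formyl-2-hydroxy-4,6-dimethoxyphenoxy)benzoate F6. Addition of the lithium acetylide of 4-ethynylanisole (2.2 equiv, THF, −78 °C) gives racemic methyl 4-{2-hydroxy-3-[1-hydroxy-3-(4-methoxyphenyl)prop-2-yn-1-yl]-4,6-dimethoxyphenoxy}benzoate F7. Oxidation with MnO2 gives methyl 4-{2-hydroxy-4,6-dimethoxy-3-[3-(4-methoxyphenyl)prop-2-ynoyl]phenoxy}benzoate F8, and amine-mediated 6-endo cyclisation (Et2NH, EtOH) returns the route to flavone 20, replacing steps 7 to 9.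

**Step 12.** Competing O-acylation or double acylation of the dianion, or addition of the enolate to the pyranone of unit 1, would consume the valuable acid chloride. The fallback sets out from 21 and 23 and esterifies them (EDC·HCl, DMAP, CH2Cl2) to 2-acetyl-3,5-bis(benzyloxy)phenyl 4-{[5,7-dimethoxy-2-(4-methoxyphenyl)-4-oxo-4H-chromen-8-yl]oxy}benzoate F9. Classical Baker–Venkataraman acyl migration (KOt-Bu, THF) then returns to 25.

**Step 14.** The 7-methoxy group of unit 1, which lies next to the aryloxy oxygen, may be lost together with the 5-methoxy group, or the 5-O-demethylation may remain incomplete at the temperature that spares it. The fallback sets out from 26 and separates the two tasks. Hydrogenolysis (H2, Pd/C, THF/MeOH) gives 5,7-dihydroxy-2-(4-{[5,7-dimethoxy-2-(4-methoxyphenyl)-4-oxo-4H-chromen-8-yl]oxy}phenyl)-4H-chromen-4-one F10. A milder chelation-controlled demethylation (AlCl3, MeCN) then removes only the peri methyl group and arrives at 27.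

## Further compounds

F1 | step 5 | 4-[2-(benzyloxy)-4,6-dimethoxyphenoxy]benzaldehyde | O=Cc1ccc(Oc2c(OC)cc(OC)cc2OCc2ccccc2)cc1
F2 | step 5 | 4-[2-(benzyloxy)-4,6-dimethoxyphenoxy]benzoic acid | OC(=O)c1ccc(Oc2c(OC)cc(OC)cc2OCc2ccccc2)cc1
F3 | step 4 | {[2-(benzyloxy)-4,6-dimethoxyphenoxy]ethynyl}trimethylsilane | C[Si](C)(C)C#COc1c(OC)cc(OC)cc1OCc1ccccc1
F4 | step 4 | methyl 5-[2-(benzyloxy)-4,6-dimethoxyphenoxy]-3-oxo-6-(trimethylsilyl)-2-oxabicyclo[2.2.2]octa-5,7-diene-7-carboxylate (racemic; one enantiomer drawn) | O=C1O[C@H]2C([Si](C)(C)C)=C(Oc3c(OC)cc(OC)cc3OCc3ccccc3)[C@@H]1C=C2C(=O)OC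
F5 | step 4 | methyl 4-[2-(benzyloxy)-4,6-dimethoxyphenoxy]-3-(trimethylsilyl)benzoate | COC(=O)c1ccc(Oc2c(OC)cc(OC)cc2OCc2ccccc2)c([Si](C)(C)C)c1
F6 | step 7 | methyl 4-(3-formyl-2-hydroxy-4,6-dimethoxyphenoxy)benzoate | COC(=O)c1ccc(Oc2c(OC)cc(OC)c(C=O)c2O)cc1
F7 | step 7 | methyl 4-{2-hydroxy-3-[1-hydroxy-3-(4-methoxyphenyl)prop-2-yn-1-yl]-4,6-dimethoxyphenoxy}benzoate (racemic) | COC(=O)c1ccc(Oc2c(OC)cc(OC)c(C(O)C#Cc3ccc(OC)cc3)c2O)cc1
F8 | step 7 | methyl 4-{2-hydroxy-4,6-dimethoxy-3-[3-(4-methoxyphenyl)prop-2-ynoyl]phenoxy}benzoate | COC(=O)c1ccc(Oc2c(OC)cc(OC)c(C(=O)C#Cc3ccc(OC)cc3)c2O)cc1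
F9 | step 12 | 2-acetyl-3,5-bis(benzyloxy)phenyl 4-{[5,7-dimethoxy-2-(4-methoxyphenyl)-4-oxo-4H-chromen-8-yl]oxy}benzoate | COc1ccc(-c2cc(=O)c3c(OC)cc(OC)c(Oc4ccc(C(=O)Oc5cc(OCc6ccccc6)cc(OCc6ccccc6)c5C(C)=O)cc4)c3o2)cc1
F10 | step 14 | 5,7-dihydroxy-2-(4-{[5,7-dimethoxy-2-(4-methoxyphenyl)-4-oxo-4H-chromen-8-yl]oxy}phenyl)-4H-chromen-4-one | COc1ccc(-c2cc(=O)c3c(OC)cc(OC)c(Oc4ccc(-c5cc(=O)c6c(O)cc(O)cc6o5)cc4)c3o2)cc1
A1 | alternative 1 | 5,8-dihydroxy-7-methoxy-2-(4-methoxyphenyl)-4H-chromen-4-one | COc1ccc(-c2cc(=O)c3c(O)cc(OC)c(O)c3o2)cc1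
A2 | alternative 1 | 4-hydroxy-3-methoxy-4-[6-(4-methoxyphenyl)-4-oxo-4H-pyran-2-yl]cyclobut-2-en-1-one (racemic) | COC1=CC(=O)C1(O)c1cc(=O)cc(-c2ccc(OC)cc2)o1
A3 | alternative 2 | 5,7-bis(benzyloxy)-2-(4-{[5,7-dimethoxy-2-(4-methoxyphenyl)-4-oxo-4H-chromen-8-yl]oxy}phenyl)-4H-chromen-4-one (identical with 26) | COc1ccc(-c2cc(=O)c3c(OC)cc(OC)c(Oc4ccc(-c5cc(=O)c6c(OCc7ccccc7)cc(OCc7ccccc7)cc6o5)cc4)c3o2)cc1
A4 | alternative 2 | (2E)-1-[3-(4-{(1E)-3-[2,4-bis(benzyloxy)-6-hydroxyphenyl]-3-oxoprop-1-en-1-yl}phenoxy)-2-hydroxy-4,6-dimethoxyphenyl]-3-(4-methoxyphenyl)prop-2-en-1-one | COc1ccc(/C=C/C(=O)c2c(O)c(Oc3ccc(/C=C/C(=O)c4c(O)cc(OCc5ccccc5)cc4OCc4ccccc4)cc3)c(OC)cc2OC)cc1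
A5 | alternative 2 | 4-(3-acetyl-2-hydroxy-4,6-dimethoxyphenoxy)benzaldehyde | CC(=O)c1c(OC)cc(OC)c(Oc2ccc(C=O)cc2)c1O
A6 | alternative 3 | 1-[2,4-bis(benzyloxy)-6-hydroxyphenyl]-3-(4-{[5,7-dimethoxy-2-(4-methoxyphenyl)-4-oxo-4H-chromen-8-yl]oxy}phenyl)prop-2-yn-1-one | COc1ccc(-c2cc(=O)c3c(OC)cc(OC)c(Oc4ccc(C#CC(=O)c5c(O)cc(OCc6ccccc6)cc5OCc5ccccc5)cc4)c3o2)cc1
A7 | alternative 3 | 3,5-bis(benzyloxy)-2-(trimethylsilyl)phenyl trifluoromethanesulfonate | C[Si](C)(C)c1c(OCc2ccccc2)cc(OCc2ccccc2)cc1OS(=O)(=O)C(F)(F)F
A8 | alternative 3 | 3-(4-{[5,7-dimethoxy-2-(4-methoxyphenyl)-4-oxo-4H-chromen-8-yl]oxy}phenyl)prop-2-ynoic acid | COc1ccc(-c2cc(=O)c3c(OC)cc(OC)c(Oc4ccc(C#CC(=O)O)cc4)c3o2)cc1
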